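The earlier runs and the new flask stem from a simulated flask for substances that don't exist; the scatter is artificial.

What is left of E in the ash run, 55.8% at 120 s, is worth setting beside Q: the ratio of the two tells you where Q stops rising.

| flask | E | remark | time |
|---|---|---|---|
| ash | 0.025 M | run made earlier |  |
| flask | 0.050 M |  | 20 min |

ash run (percent of the E charged)

| time / s | Q / % | E / % |
|---|---|---|
| 10.0 | 5.1 | 94.7 |
| 20.0 | 8.8 | 89.5 |
| 50.0 | 15.5 | 77.1 |
| 120 | 19.5 | 55.8 |

(each reading ± 0.3 percentage points)



1. time up to 20 min at which Q stands highest
2. the amount of Q, in percent of the E charged, at that time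

Run the ash flask slowly. In the first instants, up to 10.0 s, nearly all of the E lost stands as Q, the intermediate. In the middle, from 50.0 s to 120 s, E falls by 21 percentage points but Q rises by 4 points, so I take the difference to have left Q. Read over that interval of the ash run, per unit present, E goes at 0.004579 s⁻¹ and Q at 0.0141 s⁻¹. Q stops rising when making equals using, and there time drops out: Q over E equals the first constant over the second, the turning ratio, a reading of 0.324.

I assume first-order losses, so that the percentages of the ash run serve for this flask. Q over E climbs from 0.201 to 0.349 across that interval and passes the turning ratio near 1.80 min, with E near 59.4%, so I reckon Q at 19.3%. As for the end, by that reading of E the limit of 20 min lies 7.93 half-lives of E out, so I expect the top well before it.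

The forecast differs from my reckoning: 1.5 min and 23%, noting that “Doubling E leaves this unchanged if the kinetics are first order.”

The flask gives 2.05 min and 19.3%.

    E ⇌ Q (K = 1.80, k = 0.00550 s⁻¹)
    Q ⇌ X (K = 10.0, k = 0.00100 s⁻¹)
    X ⇌ L (K = 0.330, k = 0.00830 s⁻¹)
    Q → D (k = 0.00960 s⁻¹)
    Q ⇌ J (K = 0.500, k = 0.00660 s⁻¹)

At 2.05 min this flask holds Q over E at 0.350, against the turning ratio of 0.324. By its own step, both ways counted, the pair E and Q relaxes with a half-life of 1.35 min, which is shorter than the 10.5 min of the pair Q and X by its step. In the neighbour flask with 0.20 M of E, a ratio of percentages does not change with the charge if the steps are first order, so the turning ratio again gives 19.3%. The computed top there is 19.3%.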